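(The data are calculated with made-up constants, noise included.)

- Decide first what the early ratio is made of: isomer is target that has waited, so the isomer fraction at any early time is a rate constant times the mean target fraction times the time, and replacing the curve by its mean turns the ratio into a mean factor (end value over mean value) divided by that constant times the time.

| setting | blue | flask |
|---|---|---|
| substrate | 10 mM | 10 mM |
| reagent | 2 equiv | 2.00 equiv |
| free catalyst | 17 mol% | 17 mol% |
| second catalyst | 0.5 mol% | 0.5 mol% |
| impurity | 23 µM | 23 µM |
| remark | the very flask that is asked about, followed so far |  |
| time |  | 4.0 d |

- blue (time / h: target / %, isomer of the product / %, substrate / %): 1.00: 13, 0, 69; 2.00: 23, 1, 51; 3.00: 35, 3, 42; 6.00: 49, 16, 26; 12.0: 47, 43, 11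

(standard deviation of a reading: 1.5 percentage points)

* ratio of target to isomer of the product at 20 min
* ratio of target to isomer of the product at 4.0 d
* which of target and isomer of the product there is more of at 4.0 d

- the analysis behind the earlier runs scatters by 1.5 percentage points, standard deviation

- Take the constant from the blue flask between 6.00 h and 12.0 h, where target barely moves and its mean is safe: isomer gains 27 percentage points with a scatter of 1.5 points per reading, on a mean target of 48.0%, which gives the isomer clock, a first-order constant for target becoming isomer, 0.0938 h⁻¹.
- Divide by 20 min: one over clock times time is 32.0, the ratio for a target that stands flat, and a straight rise, whose mean is half the end value, gives 64.0.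
- Reforge that straight rise, the weak link: the blue flask lacks 18.0% of its charge at 1.00 h, so target seems fed from an unseen stock that starts empty, an induction period in which target grows as time squared, its mean a third of the end value, and the ratio becomes 96.0, the number to commit to.
- Carry the clock to 4.0 d: one-way loss alone leaves a share 1.23 × 10⁻⁴ of target, but the readings barely show a way back, so commit to isomer leading and to a small ratio, no firmer.
- The forecast gives 150, 0.05 and isomer of the product, calling the early value “the ratio is very large and poorly defined”.
- The flask gives 91.8, 0.0558 and isomer of the product.

    target ⇌ isomer of the product (K = 18.0, k = 0.0930 h⁻¹)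
    substrate + free catalyst ⇌ free catalyst + intermediate (K = 0.830, k = 280 L mol⁻¹ h⁻¹)
    second catalyst + impurity → spent catalyst (k = 5.00 × 10⁶ L mol⁻¹ h⁻¹)
    reagent + second catalyst + intermediate → second catalyst + target (k = 1.40 × 10⁶ L² mol⁻² h⁻¹)

- Read the early ratio through the mean factor: this flask's 91.8 stands beside 96.0 for a lagging rise, and the neighbour charged with 2.5 mM of substrate, which ends with second catalyst at 0% and impurity at 45.7% of its charge, gives 35.5, beside the flat-target value of 32.0. The way back from isomer of the product to target is the largest single effect on this flask's ratio at 4.0 d: the clock's one-way share of 1.23 × 10⁻⁴ stands beside the 3.29 × 10⁻⁴ that this flask gives with that way back taken away, against 0.0558 with it.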